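The cyclopentane bond between the methyl-bearing quaternary carbon (C4) and the cyclopropyl-flanked methine (C5) is made by an intramolecular 1,3-dipolar cycloaddition of a diazoalkane onto the trisubstituted alkene of a carvone-derived 2-carene, which closes the five-membered ring as a bridged 1-pyrazoline. The key step exploits the 1,3-relationship of the oxepane bridgeheads C1 (O-bearing) and C4 across C5 in the 2-oxabicyclo[4.2.1]nonane core: loss of N2 turns the azoalkane into a bicyclo[2.1.0]pentane whose strained C1–C4 bond then engages, in a formal (4+3) cycloaddition, the o-quinone methide from diformylphloroglucinol and isovaleraldehyde.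

Key step: step 11

Step 1
Reactants: 1 (S)-(+)-carvone
Product: 2 (S)-5-(2-chloropropan-2-yl)-2-methylcyclohex-2-en-1-one
Conditions: HCl (g), Et2O, 0 °C
Reagents that add atoms: hydrogen chloride, Cl
Why: Markovnikov hydrochlorination of the electron-rich isopropenyl group leaves the enone and the ring stereocentre untouched.

Step 2
Reactants: 2 (S)-5-(2-chloropropan-2-yl)-2-methylcyclohex-2-en-1-one
Product: 3 (1R,6S)-3,7,7-trimethylbicyclo[4.1.0]hept-3-en-2-one
Conditions: KOtBu, THF, 0 °C
Reagents that add atoms: none
Why: The α′-enolate displaces the tertiary chloride (3-exo-tet intramolecular alkylation), which can only give the cis-fused gem-dimethylcyclopropane, so both cyclopropane stereocentres follow from the carvone stereocentre.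

Step 3
Reactants: 3 (1R,6S)-3,7,7-trimethylbicyclo[4.1.0]hept-3-en-2-one
Product: 4 3,4-epoxy-3,7,7-trimethylbicyclo[4.1.0]heptan-2-one (oxirane trans to the cyclopropane)
Conditions: H2O2 (30%), NaOH (cat.), MeOH, 0 °C
Reagents that add atoms: hydrogen peroxide, OO
Why: Weitz–Scheffer nucleophilic epoxidation of the enone should occur from the face opposite the gem-dimethylcyclopropane.

Step 4
Reactants: 4 3,4-epoxy-3,7,7-trimethylbicyclo[4.1.0]heptan-2-one
Product: 5 3,7,7-trimethylbicyclo[4.1.0]hept-2-en-4-ol (hydroxyl trans to the cyclopropane)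
Conditions: N2H4·H2O, AcOH (cat.), MeOH, 0 °C to rt
Reagents that add atoms: none
Why: Wharton transposition of the epoxy ketone moves the oxygen to the carbon that will become C1 and places the alkene next to the cyclopropane.

Step 5
Reactants: 5 3,7,7-trimethylbicyclo[4.1.0]hept-2-en-4-ol
Product: 6 3,7,7-trimethylbicyclo[4.1.0]hept-2-en-4-one
Conditions: MnO2, CH2Cl2, rt
Reagents that add atoms: none
Why: Mild oxidation of the secondary allylic alcohol gives the transposed enone without touching the vinylcyclopropane.

Step 6
Reactants: 6 3,7,7-trimethylbicyclo[4.1.0]hept-2-en-4-one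
Product: 8 (1R,3S,6S)-3,7,7-trimethylbicyclo[4.1.0]heptan-4-one (methyl cis to the cyclopropane), via triethylsilyl enol ether 7 (not isolated)
Conditions: Et3SiH, RhCl(PPh3)3 (cat.), benzene, 50 °C; then 1 M HCl, THF, 0 °C
Reagents that add atoms: none
Why: Rhodium-catalysed 1,4-hydrosilylation gives the enol ether, and kinetic C-protonation on hydrolysis should occur on the face opposite the cyclopropane, which sets the methyl-bearing stereocentre with methyl cis to the cyclopropane.

Step 7
Reactants: 8 (1R,3S,6S)-3,7,7-trimethylbicyclo[4.1.0]heptan-4-one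
Product: 10 3,7,7-trimethylbicyclo[4.1.0]hept-4-en-4-yl trifluoromethanesulfonate (3-methyl cis to the cyclopropane), via lithium enolate 9 (not isolated)
Conditions: LiN(iPr)2, THF, −78 °C; then PhNTf2, −78 to 0 °C
Reagents that add atoms: N-phenylbis(trifluoromethanesulfonimide), O=S(=O)(N(c1ccccc1)S(=O)(=O)C(F)(F)F)C(F)(F)F
Why: Kinetic deprotonation at the less substituted α-CH2 and O-triflation fixes the enol triflate on the cyclopropane side without epimerising the α-methyl centre.

Step 8
Reactants: 10 3,7,7-trimethylbicyclo[4.1.0]hept-4-en-4-yl trifluoromethanesulfonate; 11 2-methyl-2-vinyl-1,3-dioxolane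
Product: 13 2-methyl-2-[2-(3,7,7-trimethylbicyclo[4.1.0]hept-4-en-4-yl)ethyl]-1,3-dioxolane, via alkylborane 12 (not isolated)
Conditions: 11, 9-BBN-H, THF, rt; then 10, Pd(dppf)Cl2 (cat.), K3PO4 (aq.), DMF, 50 °C
Reagents that add atoms: none
Why: Anti-Markovnikov hydroboration followed by B-alkyl Suzuki–Miyaura coupling with the enol triflate attaches the two-carbon tether (C2–C3) and the masked ketone to C1.

Step 9
Reactants: 13 2-methyl-2-[2-(3,7,7-trimethylbicyclo[4.1.0]hept-4-en-4-yl)ethyl]-1,3-dioxolane
Product: 14 4-(3,7,7-trimethylbicyclo[4.1.0]hept-4-en-4-yl)butan-2-one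
Conditions: PPTS (cat.), acetone/H2O, 40 °C
Reagents that add atoms: water, O
Why: Mild acid-catalysed ketal hydrolysis should spare the acid-sensitive vinylcyclopropane.

Step 10
Reactants: 14 4-(3,7,7-trimethylbicyclo[4.1.0]hept-4-en-4-yl)butan-2-one
Product: 15 N′-[4-(3,7,7-trimethylbicyclo[4.1.0]hept-4-en-4-yl)butan-2-ylidene]-4-methylbenzenesulfonohydrazide
Conditions: TsNHNH2, MeOH, rt
Reagents that add atoms: p-toluenesulfonohydrazide, Cc1ccc(cc1)S(=O)(=O)NN
Why: Routine condensation gives the tosylhydrazone, whose E/Z ratio is irrelevant because the C=N carbon becomes the diazo carbon.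

Step 11
Reactants: 15 tosylhydrazone of ketone 14
Product: 18 tetracyclic 1-pyrazoline (2,3-diazabicyclo[2.2.1]hept-2-ene fused to the dimethylnorcarane; bridgehead methyl at C4; new C4–C5 bond anti to the cyclopropane), via sodium tosylhydrazonate 16 (not isolated), via diazoalkane 17 (not isolated)
Conditions: NaH, THF, 0 °C; then toluene, 100 °C
Reagents that add atoms: none
Why: Deprotonation and thermolysis of the tosylhydrazone (aprotic Bamford–Stevens conditions) release the non-stabilised diazoalkane, which adds as a 1,3-dipole to the tethered trisubstituted alkene; the closest known reaction type is the intramolecular diazoalkane–alkene cycloaddition that gives bicyclic 1-pyrazolines. The two-atom tether rules out the fused mode, so the diazo carbon bonds to the distal alkene carbon (the C4–C5 bond, which closes the cyclopentane through the concerted suprafacial dipolar transition state) and the terminal nitrogen bonds to the proximal carbon C1 (which closes the pyrazoline), giving the bridged 2,3-diazabicyclo[2.2.1]heptene. The new C5 stereocentre is set by approach of the dipole to the alkene face opposite the gem-dimethylcyclopropane and the neighbouring methyl group, and the bridgeheads C1 and C4 are fixed by the bicycle. The step needs cycloaddition to outrun loss of N2 from the diazoalkane (carbene 1,2-hydrogen shift); the short tether, which holds the electron-rich alkene next to the dipole, should secure this.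

Step 12
Reactants: 18 tetracyclic 1-pyrazoline
Product: 19 tetracyclic bicyclo[2.1.0]pentane (C1–C4 bond formed; cyclopropane C1–C4–C5 fused to the dimethylnorcarane through C1–C5)
Conditions: hν (350 nm), pentane, 0 °C
Reagents that add atoms: none
Why: Photochemical denitrogenation of the bicyclic azoalkane gives the cyclopentane-1,3-diyl, which collapses to the housane; only the isomer with the six-membered-ring carbon exo on the new cyclopropane can form, and C5 is not touched.

Step 13
Reactants: 19 tetracyclic bicyclo[2.1.0]pentane; 20 2,4,6-trihydroxybenzene-1,3-dicarbaldehyde; 21 3-methylbutanal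
Product: 23 CNP0202714.1 (target), via o-quinone methide 22 (not isolated)
Conditions: ethylenediammonium diacetate (cat.), MeCN, 40 °C
Reagents that add atoms: none
Why: Proposed new method: the o-quinone methide 22 (Knoevenagel condensation of 20 with 21) is a strong carbon electrophile and the bent central C1–C4 bond of the bicyclo[2.1.0]pentane is a strained σ-nucleophile; attack of the methide carbon C7′ on the less hindered bridgehead C4 from the concave face (the exo faces are blocked by the bridgehead substituents) gives a tertiary cyclopentyl cation at C1 that collapses with the phenoxide oxygen on the same face, so the oxepane forms with O and C7′ cis to H-5, and the isobutyl group is expected to sit over the one-carbon bridge; the closest known reaction types are the thermal (2σ+2π) cycloadditions of bicyclo[2.1.0]pentanes with electron-poor alkenes and the hetero-Diels–Alder trapping of this quinone methide by terpene alkenes.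

Compound list
1 | (S)-(+)-carvone | CC1=CC[C@@H](CC1=O)C(C)=C | starting material
2 | (S)-5-(2-chloropropan-2-yl)-2-methylcyclohex-2-en-1-one | CC1=CC[C@@H](CC1=O)C(C)(C)Cl | intermediate
3 | (1R,6S)-3,7,7-trimethylbicyclo[4.1.0]hept-3-en-2-one | CC1=CC[C@H]2[C@@H](C1=O)C2(C)C | intermediate
4 | 3,4-epoxy-3,7,7-trimethylbicyclo[4.1.0]heptan-2-one, oxirane trans to the cyclopropane | C[C@]12O[C@H]1C[C@H]1[C@@H](C2=O)C1(C)C | intermediate
5 | 3,7,7-trimethylbicyclo[4.1.0]hept-2-en-4-ol, hydroxyl trans to the cyclopropane | CC1=C[C@@H]2[C@H](C[C@@H]1O)C2(C)C | intermediate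
6 | 3,7,7-trimethylbicyclo[4.1.0]hept-2-en-4-one | CC1=C[C@@H]2[C@H](CC1=O)C2(C)C | intermediate
7 | triethyl[(3,7,7-trimethylbicyclo[4.1.0]hept-3-en-4-yl)oxy]silane | CC1=C(O[Si](CC)(CC)CC)C[C@H]2[C@@H](C1)C2(C)C | intermediate
8 | (1R,3S,6S)-3,7,7-trimethylbicyclo[4.1.0]heptan-4-one, methyl cis to the cyclopropane | C[C@H]1C[C@@H]2[C@H](CC1=O)C2(C)C | intermediate
9 | lithium 3,7,7-trimethylbicyclo[4.1.0]hept-4-en-4-olate | C[C@H]1C[C@@H]2[C@H](C=C1O[Li])C2(C)C | intermediate
10 | 3,7,7-trimethylbicyclo[4.1.0]hept-4-en-4-yl trifluoromethanesulfonate, 3-methyl cis to the cyclopropane | C[C@H]1C[C@@H]2[C@H](C=C1OS(=O)(=O)C(F)(F)F)C2(C)C | intermediate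
11 | 2-methyl-2-vinyl-1,3-dioxolane | C=CC1(C)OCCO1 | starting material
12 | 9-[2-(2-methyl-1,3-dioxolan-2-yl)ethyl]-9-borabicyclo[3.3.1]nonane | CC1(CCB2C3CCCC2CCC3)OCCO1 | intermediate
13 | 2-methyl-2-[2-(3,7,7-trimethylbicyclo[4.1.0]hept-4-en-4-yl)ethyl]-1,3-dioxolane | C[C@H]1C[C@@H]2[C@H](C=C1CCC1(C)OCCO1)C2(C)C | intermediate
14 | 4-(3,7,7-trimethylbicyclo[4.1.0]hept-4-en-4-yl)butan-2-one | C[C@H]1C[C@@H]2[C@H](C=C1CCC(C)=O)C2(C)C | intermediate
15 | tosylhydrazone of 14 | C[C@H]1C[C@@H]2[C@H](C=C1CCC(C)=NNS(=O)(=O)c1ccc(C)cc1)C2(C)C | intermediate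
16 | sodium salt of tosylhydrazone 15 | C[C@H]1C[C@@H]2[C@H](C=C1CCC(C)=N[N-]S(=O)(=O)c1ccc(C)cc1)C2(C)C.[Na+] | intermediate
17 | 4-(3-diazobutyl)-3,7,7-trimethylbicyclo[4.1.0]hept-4-ene | C[C@H]1C[C@@H]2[C@H](C=C1CCC(C)=[N+]=[N-])C2(C)C | intermediate
18 | tetracyclic 1-pyrazoline: N=N bridge between C1 and C4, C4-methyl, C4–C5 bond anti to the cyclopropane | C[C@H]1C[C@@H]2[C@H]([C@H]3[C@]14N=N[C@]3(C)CC4)C2(C)C | intermediate
19 | tetracyclic bicyclo[2.1.0]pentane with C1–C4 bond, C4-methyl | C[C@H]1C[C@@H]2[C@H]([C@H]3[C@@]14CC[C@]34C)C2(C)C | intermediate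
20 | 2,4,6-trihydroxybenzene-1,3-dicarbaldehyde (2,4-diformylphloroglucinol) | O=Cc1c(O)cc(O)c(C=O)c1O | starting material
21 | 3-methylbutanal (isovaleraldehyde) | CC(C)CC=O | starting material
22 | o-quinone methide from 20 and 21 (alkene geometry not fixed) | CC(C)CC=C1C(=O)C(C=O)=C(O)C(C=O)=C1O | intermediate
23 | CNP0202714.1 | CC(C)C[C@H]1c2c(O)c(C=O)c(O)c(C=O)c2O[C@]23CC[C@@]1(C)[C@H]2[C@H]1[C@@H](C[C@@H]3C)C1(C)C | target

Total step count: 13
Longest linear sequence: 13 steps (from 1)

Steps most likely to fail

Step 13 (Proposed new method). The quinone methide may attack the more hindered bridgehead or the convex face, which would give a regioisomeric or diastereomeric ether. It may also dimerise faster than it is intercepted by the σ-bond, and the benzylic centre may form with poor facial control. Fallback with known reactions, setting out from 19 and coming back at 23: SnCl4-promoted Friedel–Crafts-type acylative opening of the central cyclopropane bond with 2,4,6-triacetoxybenzoyl chloride (CH2Cl2, −78 °C) gives the chloro ketone F1. Cs2CO3 in MeOH removes the acetates and the phenoxide displaces the tertiary chloride to close the benzoxepinone F2. NaBH4 gives the benzylic carbinol F3. Excess iBuMgBr converts F3 through its o-quinone methide, by addition to the less hindered face, into the isobutyl diphenol F4. Twofold ortho-formylation (MgCl2, Et3N, paraformaldehyde, MeCN) then gives 23.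

Step 11. The diazoalkane may lose N2 before it cycloadds (carbene 1,2-hydrogen shift to alkenes), or may react in a 1,1-fashion instead of the bridged 1,3-mode. Fallback, setting out from 14 and coming back at 18: condensation with benzohydrazide gives the acylhydrazone F5. Sc(OTf)3-catalysed intramolecular (3+2) cycloaddition of the acylhydrazone (azomethine-imine form) with the alkene gives the N-benzoyl pyrazolidine F6. KOH in ethylene glycol removes the benzoyl group to give the cyclic hydrazine F7, and CuCl2/O2 oxidises F7 to the azoalkane 18.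

Step 6. Protonation of the enol may show poor facial selectivity, or the α-methyl ketone may epimerise, which would erode the methyl-bearing stereocentre. Fallback, setting out from 5 and coming back at 8: hydroxyl-directed hydrogenation of the allylic alcohol with [Ir(cod)(PCy3)(py)]PF6 and H2 delivers hydrogen syn to the hydroxyl (anti to the cyclopropane) and gives the saturated alcohol F8. Oxidation with 1,1,1-triacetoxy-1,1-dihydro-1,2-benziodoxol-3(1H)-one then gives 8.

Further compounds
F1 | step 13 | 2,4,6-triacetoxyphenyl ketone at C4 with tertiary chloride at C1 (C1 configuration not fixed) | CC(=O)Oc1cc(OC(C)=O)cc(OC(C)=O)c1C(=O)[C@@]1(C)CCC2(Cl)[C@@H]1[C@H]1[C@@H](C[C@@H]2C)C1(C)C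
F2 | step 13 | benzoxepinone (C7′ ketone, two free phenols, no formyl groups) | O=C1c2c(O)cc(O)cc2O[C@]23CC[C@@]1(C)[C@H]2[C@H]1[C@@H](C[C@@H]3C)C1(C)C
F3 | step 13 | C7′ carbinol of F2 (C7′ configuration not fixed) | OC1c2c(O)cc(O)cc2O[C@]23CC[C@@]1(C)[C@H]2[C@H]1[C@@H](C[C@@H]3C)C1(C)C
F4 | step 13 | bis-deformyl target (C7′ isobutyl, two free phenols) | CC(C)C[C@H]1c2c(O)cc(O)cc2O[C@]23CC[C@@]1(C)[C@H]2[C@H]1[C@@H](C[C@@H]3C)C1(C)C
F5 | step 11 | N-benzoylhydrazone of ketone 14 | C[C@H]1C[C@@H]2[C@H](C=C1CCC(C)=NNC(=O)c1ccccc1)C2(C)C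
F6 | step 11 | N-benzoyl pyrazolidine (benzoyl on the nitrogen bound to C1) | C[C@H]1C[C@@H]2[C@H]([C@H]3[C@]14N(C(=O)c5ccccc5)N[C@]3(C)CC4)C2(C)C
F7 | step 11 | cyclic hydrazine (2,3-diazabicyclo[2.2.1]heptane) | C[C@H]1C[C@@H]2[C@H]([C@H]3[C@]14NN[C@]3(C)CC4)C2(C)C
F8 | step 6 | 3,7,7-trimethylbicyclo[4.1.0]heptan-4-ol, methyl cis and hydroxyl trans to the cyclopropane | C[C@H]1C[C@@H]2[C@H](C[C@@H]1O)C2(C)C
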